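**Retrosynthetic overview**

1. The target is a 25-membered, fully saturated macrolactone without stereocentres (C1 = lactone carbonyl, C24 = OCH2). The C19–C20 bond is read as the central sp–sp bond of a C18≡C19–C20≡C21 1,3-diyne (retro-hydrogenation) and cut by a retro-oxidative acetylene coupling into two terminal alkynes, two carbons of like (nucleophilic) polarity.
2. Enabling feature: C19 and C20 lie in an unbranched, unfunctionalised polymethylene stretch of the 25-membered ring, five and six atoms from the ring oxygen. Both can be raised to terminal acetylenic CH carbons, the ring is large enough to hold the rod-like C17–C22 diyne segment (and a spectator C12≡C13 alkyne) without strain, and the ester C1–O–C24 serves as the tether.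
3. Acyclic precursor: pent-4-yn-1-yl nonadeca-12,18-diynoate, from three commercial pieces: octa-1,7-diyne + 11-bromoundecanoic acid (acetylide alkylation, C11–C12) and pent-4-yn-1-ol (esterification, C24–O).
4. Ring order: the only ring, the 25-membered lactone, is closed in step 3 by Eglinton coupling (C19–C20); step 4 erases all three alkynes in one hydrogenation.

Key step: step 3

Remark: chain positions are numbered from the lactone carbonyl (C1) to the OCH2 carbon (C24); the target has no stereocentre, so no step sets or has to preserve configuration.

**Route**

Step 1
Reactants: 1 octa-1,7-diyne; 2 11-bromoundecanoic acid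
Product: 6 nonadeca-12,18-diynoic acid, via 1-lithioocta-1,7-diyne 3 (not isolated), via lithium 11-bromoundecanoate 4 (not isolated), via lithium nonadeca-12,18-diynoate 5 (not isolated)
Conditions: 1 (5 equiv), n-BuLi (2.1 equiv), THF, −78 → 0 °C; then 2, DMPU, 0 °C → rt; 1 M HCl work-up
Reagents that add atoms: none
Why: SN2 alkylation of a lithium acetylide by an unhindered primary bromide in THF/DMPU is standard for ω-bromoalkanoic acids carried as their lithium carboxylates (one equivalent of 3 deprotonates 2 to 4, the second alkylates it to 5), and the fivefold excess of 1 should keep lithiation, and hence alkylation, at one terminus.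

Step 2
Reactants: 6 nonadeca-12,18-diynoic acid; 7 pent-4-yn-1-ol
Product: 8 pent-4-yn-1-yl nonadeca-12,18-diynoate
Conditions: DCC (1.2 equiv), DMAP (0.1 equiv), CH2Cl2, 0 °C → rt
Reagents that add atoms: none
Why: Steglich esterification (carbodiimide activation, DMAP acyl transfer) should join an unhindered acid and a primary alcohol under neutral conditions that leave the three alkynes untouched.

Step 3
Reactants: 8 pent-4-yn-1-yl nonadeca-12,18-diynoate
Product: 9 oxacyclopentacosa-13,19,21-triyn-2-one (tetracosa-12,18,20-triyn-24-olide)
Conditions: Cu(OAc)2 (10 equiv), pyridine/MeCN (1:4), 60 °C, N2, syringe-pump addition of 8 over 10 h (final about 1 mM); aq. NH4Cl/EDTA wash, short SiO2 plug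
Reagents that add atoms: none
Why: Intramolecular Eglinton oxidative coupling: pyridine-assisted cupration turns both terminal C(sp)–H carbons (C19 and C20, both nucleophilic) into copper acetylides, divalent copper acetate oxidises them, and reductive elimination from a dinuclear copper bis(acetylide) should forge the C19–C20 sp–sp bond while copper leaves as monovalent CuOAc. The closest known reaction type is the Eglinton or Glaser–Hay macrocyclisation of α,ω-diyne esters to macrocyclic 1,3-diyne lactones. The single ring, the 25-membered lactone, is closed by direct end-to-end C–C macrocyclisation, with the ester acting as the tether between the two alkyne termini. No stereocentre is created. The step needs ring closure to outrun intermolecular coupling (cyclic dimer, oligomers), which is secured by slow addition into excess Cu(OAc)2 (pseudo-high dilution) and by a ring large enough to hold the linear C17–C22 segment without strain. Chemoselectivity is inherent, since only terminal alkynes are cuprated: the internal C12≡C13 alkyne and the ester are spectators, and the two termini can only give one constitution.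

Step 4
Reactants: 9 oxacyclopentacosa-13,19,21-triyn-2-one
Product: 10 24-tetracosanolide (oxacyclopentacosan-2-one)
Conditions: H2 (1–3 atm), 10% Pd/C, EtOAc, rt
Reagents that add atoms: none
Why: Exhaustive heterogeneous catalytic hydrogenation (six equivalents of H2) should saturate the 1,3-diyne and the isolated alkyne, while the lactone is inert to Pd/C and hydrogen.

**Compound list**

1 | octa-1,7-diyne | C#CCCCCC#C | starting material
2 | 11-bromoundecanoic acid | OC(=O)CCCCCCCCCCBr | starting material
3 | 1-lithioocta-1,7-diyne | [Li]C#CCCCCC#C | intermediate
4 | lithium 11-bromoundecanoate | [Li+].[O-]C(=O)CCCCCCCCCCBr | intermediate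
5 | lithium nonadeca-12,18-diynoate | [Li+].[O-]C(=O)CCCCCCCCCCC#CCCCCC#C | intermediate
6 | nonadeca-12,18-diynoic acid | OC(=O)CCCCCCCCCCC#CCCCCC#C | intermediate
7 | pent-4-yn-1-ol | OCCCC#C | starting material
8 | pent-4-yn-1-yl nonadeca-12,18-diynoate | C#CCCCCC#CCCCCCCCCCCC(=O)OCCCC#C | intermediate
9 | oxacyclopentacosa-13,19,21-triyn-2-one | O=C1CCCCCCCCCCC#CCCCCC#CC#CCCCO1 | intermediate
10 | 24-tetracosanolide (oxacyclopentacosan-2-one) | O=C1CCCCCCCCCCCCCCCCCCCCCCCO1 | target

**Summary**

Total step count: 4
Longest linear sequence: 4 steps (1 + 2 → 6 → 8 → 9 → 10)

**Steps most likely to fail**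

Step 3. Intermolecular oxidative coupling may keep pace with ring closure despite slow addition, diverting material into the cyclic dimer and open oligomers. The fallback makes the C19–C20 bond between two separate molecules and closes the ring at the ester instead. It sets out from 6 (together with 7) and comes back at 9. Bromination of the alkyne terminus of 7 (NBS, AgNO3 cat., acetone) should give 5-bromopent-4-yn-1-ol F1. Cadiot–Chodkiewicz cross-coupling of F1 with the terminal alkyne of 6 (CuCl cat., NH2OH·HCl, aq. EtNH2, MeOH, 0 °C → rt) should give 24-hydroxytetracosa-12,18,20-triynoic acid F2. Yamaguchi macrolactonisation of F2 (2,4,6-trichlorobenzoyl chloride, Et3N, THF; then slow addition to DMAP in toluene, 80 °C, high dilution) should close the 25-membered ring to 9, which re-enters the route at step 4.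

Step 1. Lithiation may not stay confined to one terminus of the diyne, so that a second alkylation (at the far end of 1 or at the free alkyne of the product) competes, and substitution on the sparingly soluble lithium carboxylate may be slow. The fallback installs the remote terminal alkyne by alkyne-zipper isomerisation, so that no diyne has to be differentiated and no carboxylate is alkylated. It sets out from 7 and comes back at 10. The dianion of 7 (n-BuLi 2.1 equiv, THF/DMPU, −78 °C → rt) alkylated with 1-bromotetradecane should give nonadec-4-yn-1-ol F3. Zipper isomerisation (KH, 1,3-diaminopropane, rt) should move the triple bond to the chain end to give nonadec-18-yn-1-ol F4. Jones oxidation (CrO3, H2SO4, acetone, 0 °C) should give nonadec-18-ynoic acid F5. Steglich esterification with 7 (DCC, DMAP, CH2Cl2) should give pent-4-yn-1-yl nonadec-18-ynoate F6. Eglinton closure under the conditions of step 3 should give oxacyclopentacosa-19,21-diyn-2-one F7. Hydrogenation as in step 4 should then give 10.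

Step 4. Traces of copper or pyridine carried over from step 3 may poison the palladium surface, so that the reduction stalls at the olefin stage and leaves unsaturated lactones that are hard to separate from the product. The fallback replaces surface catalysis by a stoichiometric, metal-free hydrogen transfer from diimide. It sets out from 9 and comes back at 10 directly. Diimide generated in situ from 2-nitrobenzenesulfonyl hydrazide and Et3N (large excess in repeated charges, CH2Cl2, rt) should add hydrogen in concerted syn fashion to all three triple bonds and to the cis-alkenes formed from them; no new compound is isolated on the way.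

**Further compounds**

F1 | step 3 | 5-bromopent-4-yn-1-ol | OCCCC#CBr
F2 | step 3 | 24-hydroxytetracosa-12,18,20-triynoic acid | OC(=O)CCCCCCCCCCC#CCCCCC#CC#CCCCO
F3 | step 1 | nonadec-4-yn-1-ol | OCCCC#CCCCCCCCCCCCCCC
F4 | step 1 | nonadec-18-yn-1-ol | OCCCCCCCCCCCCCCCCCC#C
F5 | step 1 | nonadec-18-ynoic acid | OC(=O)CCCCCCCCCCCCCCCCC#C
F6 | step 1 | pent-4-yn-1-yl nonadec-18-ynoate | C#CCCCCCCCCCCCCCCCCC(=O)OCCCC#C
F7 | step 1 | oxacyclopentacosa-19,21-diyn-2-one | O=C1CCCCCCCCCCCCCCCCC#CC#CCCCO1
F0 | step 4 | none | none
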